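**Retrosynthetic overview**
- The target comes from fluoride O-desilylation of its primary TBS ether.
- Key bond: ketone carbon to N-bearing carbon (C3–C2), made by an enantioselective NHC cross-aza-benzoin. The furyl-undecanal reacts as an acyl anion equivalent with an N-acetyl imine released from an α-amido sulfone; this step sets the only stereocentre.
- The aldehyde comes from linear hydroformylation of a terminal alkene. The α-amido sulfone comes from silyloxyacetaldehyde, acetamide and p-toluenesulfinic acid.
- The furan is the only ring. Its butenolide ring is built first from 2,3-dimethylmaleic anhydride (Grignard addition, then NaBH4) and aromatised by propyl addition and dehydration.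

Assumption: the triazolium precatalyst is used as the enantiomer that gives the 2S ketone; the sense is not predicted with certainty, so it is checked by chiral HPLC on the first run. All furan compounds are handled under argon, away from light.

**Step 1**
Reactants: 1 2,3-dimethylmaleic anhydride; 2 10-bromodec-1-ene
Product: 4 5-(dec-9-en-1-yl)-5-hydroxy-3,4-dimethylfuran-2(5H)-one (racemic), via dec-9-en-1-ylmagnesium bromide 3 (not isolated)
Conditions: 2, Mg, THF, rt to 40 °C; then added to 1 (1.2 equiv), THF, −78 to −20 °C; 1 M HCl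
Reagents that add atoms: none
Why: Grignard mono-addition to a cyclic anhydride, where inverse addition at −78 °C stops at the magnesium keto carboxylate, which closes to the γ-hydroxybutenolide on acidification (the new C5 centre is racemic and is erased in step 3).

**Step 2**
Reactants: 4 5-(dec-9-en-1-yl)-5-hydroxy-3,4-dimethylfuran-2(5H)-one
Product: 7 5-(dec-9-en-1-yl)-3,4-dimethylfuran-2(5H)-one (racemic), via sodium keto carboxylate 5 (not isolated), via sodium hydroxy carboxylate 6 (not isolated)
Conditions: NaBH4, 1 M NaOH, EtOH, 0 °C to rt; then 2 M HCl to pH 1, rt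
Reagents that add atoms: none
Why: Borohydride reduction of a pseudo-acid, in which base opens the lactol to the (Z)-keto carboxylate, the ketone is reduced, and acid lactonises the (Z)-γ-hydroxy acid to the butenolide (C5 racemic, erased in step 3).

**Step 3**
Reactants: 7 5-(dec-9-en-1-yl)-3,4-dimethylfuran-2(5H)-one
Product: 9 2-(dec-9-en-1-yl)-3,4-dimethyl-5-propylfuran, via 2-propyl lactol 8 (not isolated)
Conditions: n-PrMgCl, CeCl3 (1.3 equiv each), THF, −78 °C; then 1 M HCl, THF, 0 °C to rt, 10 min
Reagents that add atoms: n-propylmagnesium chloride CCC[Mg]Cl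
Why: Organocerium 1,2-addition to the lactone carbonyl (weakly basic, so γ-deprotonation is suppressed) followed by dehydrative aromatisation, the lactol losing water readily because the product is an aromatic furan; no stereocentre remains.

**Step 4**
Reactants: 9 2-(dec-9-en-1-yl)-3,4-dimethyl-5-propylfuran
Product: 10 11-(3,4-dimethyl-5-propylfuran-2-yl)undecanal
Conditions: Rh(acac)(CO)2 (0.5 mol%), BiPhePhos (1.5 mol%), CO/H2 (1:1, 10 bar), toluene, 70 °C
Reagents that add atoms: carbon monoxide [C-]#[O+]
Why: Rhodium/bisphosphite linear-selective hydroformylation puts CHO on the terminal carbon and so adds the one carbon that completes the C11 acyl chain, while the fully substituted furan offers the catalyst no reactive site.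

**Step 5**
Reactants: 11 (tert-butyldimethylsilyloxy)acetaldehyde; 12 acetamide
Product: 13 N-[2-(tert-butyldimethylsilyloxy)-1-(4-methylbenzenesulfonyl)ethyl]acetamide (racemic)
Conditions: p-TolSO2H (1.2 equiv, freshly liberated from its sodium salt), 12 (1.5 equiv), MgSO4, THF, rt, 24 h
Reagents that add atoms: p-toluenesulfinic acid Cc1ccc(cc1)S(=O)O
Why: α-Amido sulfone formation (three-component Mannich-type amidoalkylation), in which the N-acyl hemiaminal ionises under the sulfinic acid and is captured by sulfinate while MgSO4 removes water so that no aqueous acid reaches the primary silyl ether; the new centre is racemic and becomes sp2 again in step 6.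

**Step 6**
Reactants: 10 11-(3,4-dimethyl-5-propylfuran-2-yl)undecanal; 13 N-[2-(tert-butyldimethylsilyloxy)-1-(4-methylbenzenesulfonyl)ethyl]acetamide (1.5 equiv)
Product: 15 N-[(2S)-1-(tert-butyldimethylsilyloxy)-13-(3,4-dimethyl-5-propylfuran-2-yl)-3-oxotridecan-2-yl]acetamide, via N-acetyl imine 14 (not isolated)
Conditions: cis-2-(2,4,6-trichlorophenyl)-5a,10b-dihydro-4H,6H-indeno[2,1-b][1,2,4]triazolo[4,3-d][1,4]oxazin-2-ium tetrafluoroborate (20 mol%, the enantiomer that gives 2S), Cs2CO3 (1.5 equiv), 4 Å MS, CH2Cl2, −20 °C; AcOH quench at −20 °C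
Reagents that add atoms: none
Why: Proposed new method: an NHC-catalysed enantioselective cross-aza-benzoin in which the carbene adds to 10 to give the Breslow enaminol (an acyl anion equivalent), carbonate releases the N-acetyl imine 14 from 13 slowly so that it is trapped before it tautomerises to the enamide, C–C bond formation takes place on the imine face left open by the indane wall of the catalyst (organised by a hydrogen bond from the enaminol OH to the acyl imine) to set C2 as S, and collapse of the adduct frees the ketone and the carbene; the closest known reaction types are the chiral-triazolium cross-aza-benzoin of aliphatic aldehydes with N-Boc aryl imines and the thiazolium-catalysed coupling of aldehydes with N-acyl imines released from α-amido sulfones.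

**Step 7**
Reactants: 15 N-[(2S)-1-(tert-butyldimethylsilyloxy)-13-(3,4-dimethyl-5-propylfuran-2-yl)-3-oxotridecan-2-yl]acetamide
Product: 16 N-[(2S)-13-(3,4-dimethyl-5-propylfuran-2-yl)-1-hydroxy-3-oxotridecan-2-yl]acetamide (CNP0315214.1)
Conditions: HF·pyridine, pyridine, THF, 0 °C to rt
Reagents that add atoms: none
Why: Fluoride-driven O-desilylation under buffered, slightly acidic conditions, which leaves the base-labile α-amido ketone stereocentre, the β-hydroxy ketone (no retro-aldol) and the acid-sensitive furan untouched.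

**Compound list**
1 | 2,3-dimethylmaleic anhydride | CC1=C(C)C(=O)OC1=O | starting material
2 | 10-bromodec-1-ene | C=CCCCCCCCCBr | starting material
3 | dec-9-en-1-ylmagnesium bromide | C=CCCCCCCCC[Mg]Br | intermediate (not isolated)
4 | 5-(dec-9-en-1-yl)-5-hydroxy-3,4-dimethylfuran-2(5H)-one, racemic | CC1=C(C)C(O)(CCCCCCCCC=C)OC1=O | intermediate
5 | sodium (2Z)-2,3-dimethyl-4-oxotetradeca-2,13-dienoate | C=CCCCCCCCCC(=O)/C(C)=C(C)\C(=O)[O-].[Na+] | intermediate (not isolated)
6 | sodium (2Z)-4-hydroxy-2,3-dimethyltetradeca-2,13-dienoate, racemic | C=CCCCCCCCCC(O)/C(C)=C(C)\C(=O)[O-].[Na+] | intermediate (not isolated)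
7 | 5-(dec-9-en-1-yl)-3,4-dimethylfuran-2(5H)-one, racemic | CC1=C(C)C(CCCCCCCCC=C)OC1=O | intermediate
8 | 5-(dec-9-en-1-yl)-3,4-dimethyl-2-propyl-2,5-dihydrofuran-2-ol, diastereomer mixture | CCCC1(O)OC(CCCCCCCCC=C)C(C)=C1C | intermediate (not isolated)
9 | 2-(dec-9-en-1-yl)-3,4-dimethyl-5-propylfuran | C=CCCCCCCCCc1oc(CCC)c(C)c1C | intermediate
10 | 11-(3,4-dimethyl-5-propylfuran-2-yl)undecanal | O=CCCCCCCCCCCc1oc(CCC)c(C)c1C | intermediate
11 | (tert-butyldimethylsilyloxy)acetaldehyde | O=CCO[Si](C)(C)C(C)(C)C | starting material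
12 | acetamide | CC(N)=O | starting material
13 | N-[2-(tert-butyldimethylsilyloxy)-1-(4-methylbenzenesulfonyl)ethyl]acetamide, racemic | CC(=O)NC(CO[Si](C)(C)C(C)(C)C)S(=O)(=O)c1ccc(C)cc1 | intermediate
14 | N-[2-(tert-butyldimethylsilyloxy)ethylidene]acetamide | CC(=O)N=CCO[Si](C)(C)C(C)(C)C | intermediate (not isolated)
15 | N-[(2S)-1-(tert-butyldimethylsilyloxy)-13-(3,4-dimethyl-5-propylfuran-2-yl)-3-oxotridecan-2-yl]acetamide | CCCc1oc(CCCCCCCCCCC(=O)[C@H](CO[Si](C)(C)C(C)(C)C)NC(C)=O)c(C)c1C | intermediate
16 | N-[(2S)-13-(3,4-dimethyl-5-propylfuran-2-yl)-1-hydroxy-3-oxotridecan-2-yl]acetamide | CCCc1oc(CCCCCCCCCCC(=O)[C@H](CO)NC(C)=O)c(C)c1C | target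

**Totals**
Total steps: 7. Longest linear sequence: 6 (steps 1, 2, 3, 4, 6, 7); step 5 is a one-step side branch.

**Three steps most likely to fail**

Step 6 (highest risk). The aliphatic N-acetyl imine 14 may tautomerise to the enamide, the enantioselectivity is untested for this imine class, and the product can racemise under base. The fallback sets out from 10 (and uses 11) and comes back to the route at 16; it replaces the catalytic acyl anion by an auxiliary-controlled dithiane acyl anion.
- Aldehyde 10 is condensed with propane-1,3-dithiol (BF3·OEt2 0.3 equiv, CH2Cl2, −20 °C) to give 2-[10-(3,4-dimethyl-5-propylfuran-2-yl)decyl]-1,3-dithiane F1.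
- Aldehyde 11 is condensed with tert-butanesulfinamide of the handedness that delivers 1S in F4 (CuSO4, CH2Cl2) to give (E)-N-[2-(tert-butyldimethylsilyloxy)ethylidene]-2-methylpropane-2-sulfinamide F2.
- F1 is deprotonated (n-BuLi, THF, −25 °C) to 2-lithio-2-[10-(3,4-dimethyl-5-propylfuran-2-yl)decyl]-1,3-dithiane F3, which is added to F2 at −78 °C. This gives N-{(1S)-2-(tert-butyldimethylsilyloxy)-1-[2-(10-(3,4-dimethyl-5-propylfuran-2-yl)decyl)-1,3-dithian-2-yl]ethyl}-2-methylpropane-2-sulfinamide F4. In the chelated chair model for lithium nucleophiles, the sulfinamide enantiomer decides this configuration.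
- HCl in MeOH (0 °C, short) removes the sulfinyl and silyl groups to give (2S)-2-amino-2-{2-[10-(3,4-dimethyl-5-propylfuran-2-yl)decyl]-1,3-dithian-2-yl}ethan-1-ol F5, isolated as its hydrochloride.
- Ac2O in EtOAc/aqueous NaHCO3 acetylates nitrogen selectively to give N-[(1S)-1-{2-[10-(3,4-dimethyl-5-propylfuran-2-yl)decyl]-1,3-dithian-2-yl}-2-hydroxyethyl]acetamide F6.
- Non-oxidative dithiane removal (MeI, CaCO3, aqueous MeCN, 40 °C) spares the furan and gives 16.

Step 3. The butenolide may be γ-deprotonated or add propyl twice. The fallback sets out from 7 and comes back at 9; it replaces carbanion addition by hydride reduction followed by C–H lithiation and alkylation.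
- DIBAL-H (CH2Cl2, −78 °C) gives 5-(dec-9-en-1-yl)-3,4-dimethyl-2,5-dihydrofuran-2-ol F7.
- Dilute acid on work-up dehydrates it to 2-(dec-9-en-1-yl)-3,4-dimethylfuran F8.
- n-BuLi (THF, 0 °C) lithiates the one free α-position to give [5-(dec-9-en-1-yl)-3,4-dimethylfuran-2-yl]lithium F9.
- 1-Iodopropane (DMPU, 0 °C to rt) alkylates F9 to give 9.

Step 5. The silyl ether may not survive the sulfinic acid, or acetamide may condense poorly. The fallback sets out from 11 and 12 and comes back at 15; it replaces the acid-mediated sulfone condensation by a neutral benzotriazole amidoalkylation.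
- 11, 12 and 1H-benzotriazole (toluene, 4 Å MS, 60 °C) give N-[1-(1H-benzotriazol-1-yl)-2-(tert-butyldimethylsilyloxy)ethyl]acetamide F10.
- F10 is used in place of 13 under the step 6 conditions, where carbonate expels benzotriazolide to give the same imine 14 and hence 15.

**Further compounds**
F1 | step 6 | 2-[10-(3,4-dimethyl-5-propylfuran-2-yl)decyl]-1,3-dithiane | CCCc1oc(CCCCCCCCCCC2SCCCS2)c(C)c1C
F2 | step 6 | (E)-N-[2-(tert-butyldimethylsilyloxy)ethylidene]-2-methylpropane-2-sulfinamide (one enantiomer; the SMILES of F2 and F4 omit the configuration at sulfur) | CC(C)(C)S(=O)/N=C/CO[Si](C)(C)C(C)(C)C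
F3 | step 6 | 2-lithio-2-[10-(3,4-dimethyl-5-propylfuran-2-yl)decyl]-1,3-dithiane | CCCc1oc(CCCCCCCCCCC2([Li])SCCCS2)c(C)c1C
F4 | step 6 | N-{(1S)-2-(tert-butyldimethylsilyloxy)-1-[2-(10-(3,4-dimethyl-5-propylfuran-2-yl)decyl)-1,3-dithian-2-yl]ethyl}-2-methylpropane-2-sulfinamide | CC(C)(C)S(=O)N[C@@H](CO[Si](C)(C)C(C)(C)C)C1(CCCCCCCCCCc2oc(CCC)c(C)c2C)SCCCS1
F5 | step 6 | (2S)-2-amino-2-{2-[10-(3,4-dimethyl-5-propylfuran-2-yl)decyl]-1,3-dithian-2-yl}ethan-1-ol | N[C@@H](CO)C1(CCCCCCCCCCc2oc(CCC)c(C)c2C)SCCCS1
F6 | step 6 | N-[(1S)-1-{2-[10-(3,4-dimethyl-5-propylfuran-2-yl)decyl]-1,3-dithian-2-yl}-2-hydroxyethyl]acetamide | CC(=O)N[C@@H](CO)C1(CCCCCCCCCCc2oc(CCC)c(C)c2C)SCCCS1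
F7 | step 3 | 5-(dec-9-en-1-yl)-3,4-dimethyl-2,5-dihydrofuran-2-ol | OC1OC(CCCCCCCCC=C)C(C)=C1C
F8 | step 3 | 2-(dec-9-en-1-yl)-3,4-dimethylfuran | C=CCCCCCCCCc1occ(C)c1C
F9 | step 3 | [5-(dec-9-en-1-yl)-3,4-dimethylfuran-2-yl]lithium | [Li]c1oc(CCCCCCCCC=C)c(C)c1C
F10 | step 5 | N-[1-(1H-benzotriazol-1-yl)-2-(tert-butyldimethylsilyloxy)ethyl]acetamide | CC(=O)NC(CO[Si](C)(C)C(C)(C)C)n1nnc2ccccc12
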